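**Plan**
Retrosynthesis: C8–Cl is traced back to an all-cis C8–O bond (inversion) and C7–OH to a ketone; the carbocycle is then cut at C5–C6 and C8–C8a, and the pyranone at O1–C8a and C3–C4.
Enabling feature: the saturated ring carries heteroatoms on the adjacent carbons C6, C7 and C8, flanked by the carbinol C5 (on C4a) and by C8a, the oxygen-bearing β-carbon of the pyranone enone. This is a dihydroxyacetone skeleton whose two α-carbons are bonded to a former aldehyde carbon and to a carbon open to vinylic substitution.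
Forward: an arylpropanoyl unit is joined to an acetyl ketene dithioacetal (Claisen), the 2-methylsulfanyl-4-pyranone ring is closed and formylated, and the carbocycle is then closed in one operation with 2,2-dimethyl-1,3-dioxan-5-one (proline aldol for C5–C6, vinylic substitution for C8–C8a) as an acetonide-bridged bicycle.
Stereochemistry: L-proline fixes C5 and C6 (anti aldol, O5 cis to O6), the isopropylidene tether forces O8 cis to O6, hydride approach away from the tether gives the all-cis C7 alcohol, and chloride enters C8 with inversion through a 6,8-cyclic sulfate.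

Key step: step 5

Remark: chromone numbering (O1, C2, C3, C4, C4a, C5–C8, C8a) is used throughout, "tetrahydrochromone" means 5,6,7,8-tetrahydro-4H-chromen-4-one, TBS = tert-butyldimethylsilyl, Ar = 3-(TBS-oxy)-4-methoxyphenyl, and 1, 4 and 10 are assumed to be catalogue chemicals (4 is otherwise one step from acetone, CS2 and MeI).

**Step 1**
Reactants: 1 3-(3-hydroxy-4-methoxyphenyl)propanoic acid
Product: 3 3-[3-(tert-butyldimethylsilyloxy)-4-methoxyphenyl]propanoic acid, via bis-silyl ester 2 (not isolated)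
Conditions: TBSCl (2.3 equiv), imidazole, DMF, rt; then AcOH/THF/H2O (3:1:1), rt
Reagents that add atoms: tert-butyldimethylsilyl chloride, CC(C)(C)[Si](C)(C)Cl
Why: Imidazole-mediated silylation of phenol and acid followed by selective hydrolysis of the silyl ester, which is far more labile than the aryl silyl ether.

**Step 2**
Reactants: 3 3-[3-(tert-butyldimethylsilyloxy)-4-methoxyphenyl]propanoic acid; 4 4,4-bis(methylsulfanyl)but-3-en-2-one
Product: 6 1-Ar-7,7-bis(methylsulfanyl)hept-6-ene-3,5-dione, via acyl imidazole 5 (not isolated)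
Conditions: 3, 1,1'-carbonyldiimidazole, THF, rt; added to 4 (2.2 equiv)/LiN(SiMe3)2 (2.2 equiv), THF, −78 to 0 °C; aq. NH4Cl
Reagents that add atoms: none
Why: Crossed Claisen C-acylation of the kinetic lithium enolate of the methyl ketone by an N-acylimidazole; the second equivalent of enolate takes up the acidic proton of the β-diketone and no alkoxide is released that could attack the aryl silyl ether.

**Step 3**
Reactants: 6 1-Ar-7,7-bis(methylsulfanyl)hept-6-ene-3,5-dione
Product: 7 2-(2-Ar-ethyl)-6-(methylsulfanyl)-4H-pyran-4-one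
Conditions: TsOH·H2O (10 mol %), toluene, 80 °C
Reagents that add atoms: none
Why: Acid-catalysed intramolecular vinylic substitution (6-endo-trig addition–elimination) of the enol oxygen at the bis(methylsulfanyl) carbon with loss of methanethiol, the closure by which 2-hydroxyaryl ketene dithioacetals give 2-methylsulfanylchromones.

**Step 4**
Reactants: 7 2-(2-Ar-ethyl)-6-(methylsulfanyl)-4H-pyran-4-one
Product: 9 6-(2-Ar-ethyl)-2-(methylsulfanyl)-4-oxo-4H-pyran-3-carbaldehyde, via iminium chloride 8 (not isolated)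
Conditions: POCl3 (1.5 equiv), DMF, 0 to 50 °C; then ice/H2O
Reagents that add atoms: N,N-dimethylformamide, CN(C)C=O; water, O
Why: Vilsmeier–Haack formylation at the ring carbon between the carbonyl and the methylsulfanyl-bearing carbon, the α-carbon of a push–pull ketene O,S-acetal activated by both O1 and sulfur (as in the α-formylation of α-oxo ketene dithioacetals), which should react before the other ring CH and the silyloxyanisole ring; water then hydrolyses the iminium salt.

**Step 5**
Reactants: 9 6-(2-Ar-ethyl)-2-(methylsulfanyl)-4-oxo-4H-pyran-3-carbaldehyde; 10 2,2-dimethyl-1,3-dioxan-5-one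
Product: 12 (5S,6S,8R)-2-(2-Ar-ethyl)-5-hydroxy-6,8-O-isopropylidene-7-oxo-5,6,7,8-tetrahydrochromone, via anti-aldol adduct 11 (not isolated)
Conditions: L-proline (30 mol %), 10 (3 equiv), DMF, 4 °C, then 40 °C under an N2 sweep
Reagents that add atoms: none
Why: Proposed new method: L-proline and 10 form the ring-locked E-enamine, which adds to the formyl group of 9 through the hydrogen-bonded enamine–carboxylic acid transition state to give anti-aldol 11 (C5–C6); the enamine re-formed toward the free α-methylene then attacks C8a of the 2-methylsulfanylpyranone and methanethiol is expelled (C8–C8a), which also releases the catalyst. The closest known reaction types are the proline-catalysed anti-aldol of 2,2-dimethyl-1,3-dioxan-5-one with aldehydes, the α,α'-annulation of cyclic ketone enamines with 1,3-bis-electrophiles to bicyclo[3.3.1]nonan-9-ones, and the displacement of the methylsulfanyl group of 2-methylsulfanyl-4-pyranones and -chromones by carbon nucleophiles; their union in one operation is new. The carbocycle closes by 6-endo-trig addition of the enamine carbon to the C8a=C4a bond (enamine double bond inside the forming ring) followed by β-elimination, giving a 3,3-dimethyl-2,4-dioxabicyclo[3.3.1]nonan-9-one fused to the pyranone. C6 is set by the catalyst through the enamine face exposed in that transition state, C5 by its anti topology, which places O5 cis to O6 on the new ring, and C8 by the isopropylidene tether, which can only span a cis-6,8 pair. The step needs the carbon nucleophile to outrun the proline nitrogen at C8a and the catalyst-controlled aldol to fix C5 and C6; the non-enolisable, strongly electrophilic aldehyde, the intramolecularity of the second bond formation and the still epimerisable C8 (which follows C6 whichever bond forms first) should secure this. Once closed, the ketone has only bridgehead α-hydrogens, so retro-aldol cleavage and dehydration toward an aromatic chromone are blocked.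

**Step 6**
Reactants: 12 (5S,6S,8R)-2-(2-Ar-ethyl)-5-hydroxy-6,8-O-isopropylidene-7-oxo-5,6,7,8-tetrahydrochromone
Product: 13 (5S,6S,7S,8S)-2-(2-Ar-ethyl)-5,7-dihydroxy-6,8-O-isopropylidene-5,6,7,8-tetrahydrochromone
Conditions: NaBH4, MeOH/CH2Cl2 (1:1), −40 °C
Reagents that add atoms: none
Why: Hydride reduction under steric approach control: the isopropylidene carbon and its outward methyl lie across the acetal face of the bridging C7 carbonyl (the inward methyl rules out a chair dioxane), so borohydride should enter from the carbocycle face past only the C5 hydrogen and give the 7S alcohol cis to O5, O6 and O8, while the vinylogous ester carbonyl C4 is not reduced at −40 °C.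

**Step 7**
Reactants: 13 (5S,6S,7S,8S)-2-(2-Ar-ethyl)-5,7-dihydroxy-6,8-O-isopropylidene-5,6,7,8-tetrahydrochromone
Product: 14 (5S,6S,7S,8S)-2-(2-Ar-ethyl)-5,7-bis(tert-butyldimethylsilyloxy)-6,8-O-isopropylidene-5,6,7,8-tetrahydrochromone
Conditions: TBSOTf (3 equiv), 2,6-lutidine, CH2Cl2, 0 °C to rt
Reagents that add atoms: tert-butyldimethylsilyl trifluoromethanesulfonate, CC(C)(C)[Si](C)(C)OS(=O)(=O)C(F)(F)F
Why: Silyl triflate silylation with 2,6-lutidine is strong enough for the hindered C7 hydroxyl and gives ethers that later leave with fluoride under non-basic conditions.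

**Step 8**
Reactants: 14 (5S,6S,7S,8S)-2-(2-Ar-ethyl)-5,7-bis(tert-butyldimethylsilyloxy)-6,8-O-isopropylidene-5,6,7,8-tetrahydrochromone
Product: 15 (5S,6S,7S,8S)-2-(2-Ar-ethyl)-5,7-bis(tert-butyldimethylsilyloxy)-6,8-dihydroxy-5,6,7,8-tetrahydrochromone
Conditions: pyridinium p-toluenesulfonate (0.3 equiv), MeOH, 40 °C
Reagents that add atoms: none
Why: Acid-catalysed transacetalisation with methanol removes the strained 1,3-diaxial isopropylidene bridge, while secondary and aryl TBS ethers withstand this weak acid.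

**Step 9**
Reactants: 15 (5S,6S,7S,8S)-2-(2-Ar-ethyl)-5,7-bis(tert-butyldimethylsilyloxy)-6,8-dihydroxy-5,6,7,8-tetrahydrochromone
Product: 17 (5S,6S,7S,8S)-2-(2-Ar-ethyl)-5,7-bis(tert-butyldimethylsilyloxy)-5,6,7,8-tetrahydrochromone-6,8-diyl cyclic sulfate, via cyclic sulfite 16 (not isolated)
Conditions: SOCl2, Et3N, CH2Cl2, 0 °C; then RuCl3·3H2O (2 mol %), NaIO4, MeCN/CH2Cl2/H2O, 0 °C, short contact
Reagents that add atoms: thionyl chloride, O=S(Cl)Cl; sodium periodate, [Na+].[O-]I(=O)(=O)=O
Why: Cyclic sulfate synthesis by way of the sulfite: the cis-1,3-diol closes to the six-membered sulfite with SOCl2, and RuO4 formed from RuCl3 and NaIO4 oxidises it to the sulfate within minutes, no sulfide being left in the molecule.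

**Step 10**
Reactants: 17 (5S,6S,7S,8S)-2-(2-Ar-ethyl)-5,7-bis(tert-butyldimethylsilyloxy)-5,6,7,8-tetrahydrochromone-6,8-diyl cyclic sulfate
Product: 19 (5S,6S,7S,8R)-2-(2-Ar-ethyl)-8-chloro-6-hydroxy-5,7-bis(tert-butyldimethylsilyloxy)-5,6,7,8-tetrahydrochromone, via lithium sulfate monoester 18 (not isolated)
Conditions: LiCl (3 equiv), DMF, 40 °C; then H2SO4 (cat.), H2O (2 equiv), THF, rt
Reagents that add atoms: lithium chloride, [Li+].[Cl-]
Why: SN2 opening of the cyclic sulfate by chloride at C8, the allylic carbon next to C8a and the one flanked by a single oxygenated carbon, should invert C8 to the 8R chloride trans to O7, and acid hydrolysis of the sulfate monoester by S–O cleavage frees the C6 hydroxyl with retention.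

**Step 11**
Reactants: 19 (5S,6S,7S,8R)-2-(2-Ar-ethyl)-8-chloro-6-hydroxy-5,7-bis(tert-butyldimethylsilyloxy)-5,6,7,8-tetrahydrochromone
Product: 20 (5S,6S,7S,8R)-8-chloro-5,6,7-trihydroxy-2-[2-(3-hydroxy-4-methoxyphenyl)ethyl]-5,6,7,8-tetrahydrochromone
Conditions: HF·pyridine, pyridine, THF, 0 °C to rt
Reagents that add atoms: none
Why: Fluoride-mediated desilylation removes the two secondary and the aryl silyl ethers under buffered, non-basic conditions, so the trans-7-hydroxy-8-chloride cannot close to an epoxide and C5 is not ionised.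

**Compound list**
1 | 3-(3-hydroxy-4-methoxyphenyl)propanoic acid | COc1ccc(CCC(=O)O)cc1O | starting material
2 | tert-butyldimethylsilyl 3-[3-(tert-butyldimethylsilyloxy)-4-methoxyphenyl]propanoate (not isolated) | COc1ccc(CCC(=O)O[Si](C)(C)C(C)(C)C)cc1O[Si](C)(C)C(C)(C)C | intermediate
3 | 3-[3-(tert-butyldimethylsilyloxy)-4-methoxyphenyl]propanoic acid | COc1ccc(CCC(=O)O)cc1O[Si](C)(C)C(C)(C)C | intermediate
4 | 4,4-bis(methylsulfanyl)but-3-en-2-one | CC(=O)C=C(SC)SC | starting material
5 | 1-{3-[3-(tert-butyldimethylsilyloxy)-4-methoxyphenyl]propanoyl}imidazole (not isolated) | COc1ccc(CCC(=O)n2ccnc2)cc1O[Si](C)(C)C(C)(C)C | intermediate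
6 | 1-[3-(tert-butyldimethylsilyloxy)-4-methoxyphenyl]-7,7-bis(methylsulfanyl)hept-6-ene-3,5-dione | COc1ccc(CCC(=O)CC(=O)C=C(SC)SC)cc1O[Si](C)(C)C(C)(C)C | intermediate
7 | 2-{2-[3-(tert-butyldimethylsilyloxy)-4-methoxyphenyl]ethyl}-6-(methylsulfanyl)-4H-pyran-4-one | COc1ccc(CCc2cc(=O)cc(SC)o2)cc1O[Si](C)(C)C(C)(C)C | intermediate
8 | N-{[6-(2-Ar-ethyl)-2-(methylsulfanyl)-4-oxo-4H-pyran-3-yl]methylidene}-N-methylmethanaminium chloride (not isolated) | COc1ccc(CCc2cc(=O)c(C=[N+](C)C)c(SC)o2)cc1O[Si](C)(C)C(C)(C)C.[Cl-] | intermediate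
9 | 6-{2-[3-(tert-butyldimethylsilyloxy)-4-methoxyphenyl]ethyl}-2-(methylsulfanyl)-4-oxo-4H-pyran-3-carbaldehyde | COc1ccc(CCc2cc(=O)c(C=O)c(SC)o2)cc1O[Si](C)(C)C(C)(C)C | intermediate
10 | 2,2-dimethyl-1,3-dioxan-5-one | CC1(C)OCC(=O)CO1 | starting material
11 | (4S)-4-{(S)-hydroxy[6-(2-Ar-ethyl)-2-(methylsulfanyl)-4-oxo-4H-pyran-3-yl]methyl}-2,2-dimethyl-1,3-dioxan-5-one (not isolated) | COc1ccc(CCc2cc(=O)c(c(SC)o2)[C@H](O)[C@@H]3OC(C)(C)OCC3=O)cc1O[Si](C)(C)C(C)(C)C | intermediate
12 | (5S,6S,8R)-2-(2-Ar-ethyl)-5-hydroxy-6,8-O-isopropylidene-7-oxo-5,6,7,8-tetrahydrochromone (O5, O6, O8 all cis) | COc1ccc(CCc2cc(=O)c3c(o2)[C@@H](OC(C)(C)O4)C(=O)[C@@H]4[C@H]3O)cc1O[Si](C)(C)C(C)(C)C | intermediate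
13 | (5S,6S,7S,8S)-2-(2-Ar-ethyl)-5,7-dihydroxy-6,8-O-isopropylidene-5,6,7,8-tetrahydrochromone (all four oxygens cis; the C8 descriptor differs from 12 by priority only) | COc1ccc(CCc2cc(=O)c3c(o2)[C@@H](OC(C)(C)O4)[C@@H](O)[C@@H]4[C@H]3O)cc1O[Si](C)(C)C(C)(C)C | intermediate
14 | (5S,6S,7S,8S)-2-(2-Ar-ethyl)-5,7-bis(tert-butyldimethylsilyloxy)-6,8-O-isopropylidene-5,6,7,8-tetrahydrochromone | COc1ccc(CCc2cc(=O)c3c(o2)[C@@H](OC(C)(C)O4)[C@@H](O[Si](C)(C)C(C)(C)C)[C@@H]4[C@H]3O[Si](C)(C)C(C)(C)C)cc1O[Si](C)(C)C(C)(C)C | intermediate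
15 | (5S,6S,7S,8S)-2-(2-Ar-ethyl)-5,7-bis(tert-butyldimethylsilyloxy)-6,8-dihydroxy-5,6,7,8-tetrahydrochromone | COc1ccc(CCc2cc(=O)c3c(o2)[C@@H](O)[C@@H](O[Si](C)(C)C(C)(C)C)[C@@H](O)[C@H]3O[Si](C)(C)C(C)(C)C)cc1O[Si](C)(C)C(C)(C)C | intermediate
16 | 6,8-cyclic sulfite of 15, either configuration at sulfur (not isolated) | COc1ccc(CCc2cc(=O)c3c(o2)[C@@H](OS(=O)O4)[C@@H](O[Si](C)(C)C(C)(C)C)[C@@H]4[C@H]3O[Si](C)(C)C(C)(C)C)cc1O[Si](C)(C)C(C)(C)C | intermediate
17 | (5S,6S,7S,8S)-6,8-cyclic sulfate of 15 | COc1ccc(CCc2cc(=O)c3c(o2)[C@@H](OS(=O)(=O)O4)[C@@H](O[Si](C)(C)C(C)(C)C)[C@@H]4[C@H]3O[Si](C)(C)C(C)(C)C)cc1O[Si](C)(C)C(C)(C)C | intermediate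
18 | lithium (5S,6S,7S,8R)-2-(2-Ar-ethyl)-8-chloro-5,7-bis(tert-butyldimethylsilyloxy)-5,6,7,8-tetrahydrochromon-6-yl sulfate (not isolated) | COc1ccc(CCc2cc(=O)c3c(o2)[C@H](Cl)[C@@H](O[Si](C)(C)C(C)(C)C)[C@@H](OS(=O)(=O)[O-])[C@H]3O[Si](C)(C)C(C)(C)C)cc1O[Si](C)(C)C(C)(C)C.[Li+] | intermediate
19 | (5S,6S,7S,8R)-2-(2-Ar-ethyl)-8-chloro-6-hydroxy-5,7-bis(tert-butyldimethylsilyloxy)-5,6,7,8-tetrahydrochromone | COc1ccc(CCc2cc(=O)c3c(o2)[C@H](Cl)[C@@H](O[Si](C)(C)C(C)(C)C)[C@@H](O)[C@H]3O[Si](C)(C)C(C)(C)C)cc1O[Si](C)(C)C(C)(C)C | intermediate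
20 | (5S,6S,7S,8R)-8-chloro-5,6,7-trihydroxy-2-[2-(3-hydroxy-4-methoxyphenyl)ethyl]-5,6,7,8-tetrahydro-4H-chromen-4-one (5-, 6-, 7-OH cis; 8-Cl trans) | COc1ccc(CCc2cc(=O)c3c(o2)[C@H](Cl)[C@@H](O)[C@@H](O)[C@H]3O)cc1O | target

**Totals**
Total step count: 11. Longest linear sequence: 11 steps (from 1; 4 and 10 enter as purchased compounds).

**Steps most likely to fail**

1. Step 5. The proline nitrogen may itself substitute the methylsulfanyl group at C8a and drain the catalyst, the sequence may stall after the first C–C bond, or the vinylic substitution may run ahead of the aldol and erode control at C5 and C6. The fallback is stepwise and uses known chemistry. It sets out from 9 and 10: the L-proline aldol is run cold (DMF, 4 °C) and stopped at the anti-aldol 11, which is isolated. Its hydroxyl is silylated (TBSOTf, 2,6-lutidine) to the silyl ether of the aldol adduct F1. Kinetic deprotonation of the unsubstituted α-methylene with LiN(SiMe3)2 (THF, −78 to −20 °C) gives a lithium enolate that closes onto C8a by addition–elimination with loss of methanethiolate, giving the 5-O-silyl bicyclic ketone F2. NaBH4 reduction as in step 6 gives the 5-O-silyl 7-alcohol F3, and silylation of its C7 hydroxyl (TBSOTf, 2,6-lutidine) rejoins the route at 14.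

2. Step 4. The Vilsmeier reagent may bind the pyranone carbonyl oxygen (chloropyrylium formation), which shuts down electrophilic attack on the ring, or the vinylogous α-methylene of the side chain may be attacked on heating. The fallback sets out from 7: electrophilic iodination at the same ring carbon (N-iodosuccinimide, cat. CF3CO2H, MeCN) gives the iodopyranone F4. Iodine–magnesium exchange with i-PrMgCl·LiCl (THF, −40 °C) and a DMF quench deliver aldehyde 9, where the route is rejoined.

3. Step 10. Substitution at the secondary C8 of the six-membered sulfate may be slow, so that E2 loss of the C7 hydrogen competes on warming, or a silyl ether may be lost while the sulfate monoester is hydrolysed. The fallback sets out from diol 15 and leaves out the sulfate: an Appel chlorination (PPh3, N-chlorosuccinimide, THF, 0 °C to rt) activates the diol as an alkoxyphosphonium (or 6,8-dioxaphosphorane), which should collapse by chloride attack at the allylic C8 with inversion. This gives 19 directly, where the route is rejoined; no compound outside the list is formed (F0).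

**Further compounds**
F1 | step 5 | (4S)-4-{(S)-(tert-butyldimethylsilyloxy)[6-(2-Ar-ethyl)-2-(methylsulfanyl)-4-oxo-4H-pyran-3-yl]methyl}-2,2-dimethyl-1,3-dioxan-5-one | COc1ccc(CCc2cc(=O)c(c(SC)o2)[C@H](O[Si](C)(C)C(C)(C)C)[C@@H]3OC(C)(C)OCC3=O)cc1O[Si](C)(C)C(C)(C)C
F2 | step 5 | (5S,6S,8R)-2-(2-Ar-ethyl)-5-(tert-butyldimethylsilyloxy)-6,8-O-isopropylidene-7-oxo-5,6,7,8-tetrahydrochromone | COc1ccc(CCc2cc(=O)c3c(o2)[C@@H](OC(C)(C)O4)C(=O)[C@@H]4[C@H]3O[Si](C)(C)C(C)(C)C)cc1O[Si](C)(C)C(C)(C)C
F3 | step 5 | (5S,6R,7S,8S)-2-(2-Ar-ethyl)-5-(tert-butyldimethylsilyloxy)-7-hydroxy-6,8-O-isopropylidene-5,6,7,8-tetrahydrochromone | COc1ccc(CCc2cc(=O)c3c(o2)[C@@H](OC(C)(C)O4)[C@@H](O)[C@@H]4[C@H]3O[Si](C)(C)C(C)(C)C)cc1O[Si](C)(C)C(C)(C)C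
F4 | step 4 | 6-{2-[3-(tert-butyldimethylsilyloxy)-4-methoxyphenyl]ethyl}-3-iodo-2-(methylsulfanyl)-4H-pyran-4-one | COc1ccc(CCc2cc(=O)c(I)c(SC)o2)cc1O[Si](C)(C)C(C)(C)C
F0 | step 10 | none | none
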